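**Retrosynthetic overview**
1. All six C2/C3 stereocentres are bought: (+)-catechin 1 is the central unit and (2R,3R)-fustin 2 supplies both outer units. No ring is constructed; all nine arrive intact.
2. 2 is reduced to flavan-3,4-diol 3, whose acid-generated quinone methide 4 is the C4 electrophile.
3. Both interflavanyl bonds (C4–C8 and C4–C6) are made in one pot by two successive Friedel–Crafts alkylations of ring A of 1 with 4. The dimers 5 (4β→8) and 6 (4β→6) both converge on target 7.
4. Both new C4 centres are set under the influence of the adjacent bought C3/C2 centres, and the 4β,4β (3,4-cis, 3,4-cis) isomer is isolated.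

Assumption: (+)-catechin and (2R,3R)-fustin (natural trans-dihydrofisetin) are taken as purchasable enantiopure natural products.

The target is fisetinidol-(4β→6)-[fisetinidol-(4β→8)]-catechin. Each outer unit is 2R,3S,4R (2,3-trans-3,4-cis) and the core is 2R,3S.

**Step 1**
Reactants: 2 (2R,3R)-fustin
Product: 3 (2R,3S,4R)-2-(3,4-dihydroxyphenyl)chromane-3,4,7-triol (mollisacacidin)
Conditions: NaBH4 (3 equiv), EtOH, 0 °C to rt, N2, 3 h; H2O, dil. AcOH to pH 6–7, EtOAc extraction
Reagents that add atoms: none
Why: Borohydride reduction of the aryl ketone; axial hydride attack on the half-chair (2-aryl and 3-OH equatorial) gives the equatorial 4-OH, i.e. the 3,4-trans (4R) diol, with C2 and C3 untouched (C4 is ionised again in the next step, so any 4-epimer is harmless).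

**Step 2**
Reactants: 1 (+)-catechin (1.0 equiv); 3 mollisacacidin (2.2 equiv)
Product: 7 fisetinidol-(4β→6)-[fisetinidol-(4β→8)]-catechin, via quinone methide 4 (not isolated), via fisetinidol-(4β→8)-catechin 5 (not isolated), via fisetinidol-(4β→6)-catechin 6 (not isolated)
Conditions: 0.1 M aq HCl, rt, N2, 24 h (3 added in three portions over 6 h); EtOAc extraction; Sephadex LH-20 (EtOH), then C18 HPLC (MeOH–H2O)
Reagents that add atoms: none
Why: Acid-catalysed loss of the benzylic 4-OH of 3 gives the 7-oxygen-stabilised para-quinone methide 4 (flavan-4-yl cation), which alkylates ring A of catechin in two successive Friedel–Crafts reactions at C8 and C6, its only strongly nucleophilic carbons, so both dimers 5 and 6 funnel into the same angular trimer and growth largely stops there because the remaining resorcinol and catechol rings are far weaker nucleophiles; each new C4 centre is set by the adjacent bought C3/C2 centres, which in this 5-deoxy series allow attack on both faces (expected 4α : 4β roughly 2 : 1 per bond), so 7 is the minor 4β,4β member of four diastereomeric trimers and is separated from them by chromatography, the 5-deoxy interflavanyl bonds being stable to this acid so no centre is scrambled.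

**Compound list**
1 | (+)-catechin, (2R,3S)-2-(3,4-dihydroxyphenyl)chromane-3,5,7-triol | Oc1cc(O)c2c(c1)O[C@H](c1ccc(O)c(O)c1)[C@@H](O)C2 | starting material
2 | (2R,3R)-fustin, (2R,3R)-2-(3,4-dihydroxyphenyl)-3,7-dihydroxychroman-4-one | Oc1ccc2c(c1)O[C@H](c1ccc(O)c(O)c1)[C@@H](O)C2=O | starting material
3 | mollisacacidin, (2R,3S,4R)-2-(3,4-dihydroxyphenyl)chromane-3,4,7-triol (2,3-trans-3,4-trans) | Oc1ccc2c(c1)O[C@H](c1ccc(O)c(O)c1)[C@@H](O)[C@@H]2O | intermediate
4 | quinone methide, (2R,3S)-2-(3,4-dihydroxyphenyl)-3-hydroxy-2,3-dihydro-7H-chromen-7-one | O=C1C=CC2=C[C@H](O)[C@@H](c3ccc(O)c(O)c3)OC2=C1 | intermediate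
5 | fisetinidol-(4β→8)-catechin, (2R,3S)-2-(3,4-dihydroxyphenyl)-8-[(2R,3S,4R)-2-(3,4-dihydroxyphenyl)-3,7-dihydroxychroman-4-yl]chromane-3,5,7-triol | Oc1cc(O)c2c(c1[C@H]3c4ccc(O)cc4O[C@H](c4ccc(O)c(O)c4)[C@H]3O)O[C@H](c1ccc(O)c(O)c1)[C@@H](O)C2 | intermediate
6 | fisetinidol-(4β→6)-catechin, (2R,3S)-2-(3,4-dihydroxyphenyl)-6-[(2R,3S,4R)-2-(3,4-dihydroxyphenyl)-3,7-dihydroxychroman-4-yl]chromane-3,5,7-triol | Oc1ccc2c(c1)O[C@H](c1ccc(O)c(O)c1)[C@@H](O)[C@H]2c1c(O)c2c(cc1O)O[C@H](c1ccc(O)c(O)c1)[C@@H](O)C2 | intermediate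
7 | fisetinidol-(4β→6)-[fisetinidol-(4β→8)]-catechin, (2R,3S)-2-(3,4-dihydroxyphenyl)-6,8-bis[(2R,3S,4R)-2-(3,4-dihydroxyphenyl)-3,7-dihydroxychroman-4-yl]chromane-3,5,7-triol | Oc1ccc2c(c1)O[C@H](c1ccc(O)c(O)c1)[C@@H](O)[C@H]2c1c(O)c2c(c([C@H]3c4ccc(O)cc4O[C@H](c4ccc(O)c(O)c4)[C@H]3O)c1O)O[C@H](c1ccc(O)c(O)c1)[C@@H](O)C2 | target

**Totals**
Total step count: 2. Longest linear sequence: 2 steps (2 → 3 → 7; 1 enters at step 2).

**Steps most likely to fail, with fallbacks**

The route has only two steps, so both are ranked, the more fragile first.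

Step 2 is the most fragile. The one-pot condensation gives four diastereomeric angular trimers beside dimers and some higher oligomers, 7 is the least abundant of the four, and 3 can self-condense in aqueous acid. The fallback changes the electrophile, its activation and the order of events, building the trimer stepwise through an isolated dimer. It sets out from 3, which is converted with phenylmethanethiol (BnSH, AcOH, EtOH, 80 °C) into 4α-benzylsulfanylfisetinidol F1, used with any 4β epimer because C4 is ionised again. F1 (1 equiv) is coupled with 1 (4 equiv) under thiophilic activation with AgBF4 (2.5 equiv) in dry THF at 0 °C, where no free diol is present to self-condense, and the 4β→8 dimer 5 is isolated (Sephadex LH-20, then C18 HPLC). A second coupling of pure 5 with F1 (1.5 equiv, AgBF4, THF, 0 °C) can then give only two trimers, the 4α→6 and 4β→6 epimers, and separation of the latter comes back to the route at 7.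

Step 1 is second. Under basic borohydride conditions the free phenoxides of 2 can open ring C (chalcone formation, erosion of C2/C3), and 3 self-condenses if the work-up turns acidic. The fallback is a protect, reduce, release sequence that sets out from 2. Silylation (TBSCl 3.3 equiv, imidazole, DMF, 0 °C) gives 7,3',4'-tris-O-TBS-fustin F2. Reduction (NaBH4, THF–EtOH, −10 °C) gives 7,3',4'-tris-O-TBS-mollisacacidin F3. Buffered desilylation (TBAF/AcOH 1:1, THF, 0 °C) comes back to the route at 3.

**Further compounds**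
F1 | step 2 | 4α-benzylsulfanylfisetinidol, (2R,3R,4R)-4-(benzylsulfanyl)-2-(3,4-dihydroxyphenyl)chromane-3,7-diol | Oc1ccc2c(c1)O[C@H](c1ccc(O)c(O)c1)[C@@H](O)[C@@H]2SCc1ccccc1
F2 | step 1 | 7,3',4'-tris-O-(tert-butyldimethylsilyl)-(2R,3R)-fustin | CC(C)(C)[Si](C)(C)Oc1ccc2c(c1)O[C@H](c1ccc(O[Si](C)(C)C(C)(C)C)c(O[Si](C)(C)C(C)(C)C)c1)[C@@H](O)C2=O
F3 | step 1 | 7,3',4'-tris-O-(tert-butyldimethylsilyl)-(2R,3S,4R)-mollisacacidin | CC(C)(C)[Si](C)(C)Oc1ccc2c(c1)O[C@H](c1ccc(O[Si](C)(C)C(C)(C)C)c(O[Si](C)(C)C(C)(C)C)c1)[C@@H](O)[C@@H]2O
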